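**Retrosynthetic overview**

1. Target 16 ⇐ E-selective Horner–Wadsworth–Emmons olefination of the ten-membered phosphonoacetate lactone 12 with epoxy aldehyde 15 (from (E)-crotyl alcohol by Sharpless epoxidation).
2. 12 ⇐ two-atom ring expansion (acyl shift from O7 to O9, eight- to ten-membered) of the (Z)-lactone 11.
3. 11 ⇐ ring-closing metathesis of diene ester 10; an eight-membered ring can only hold a cis olefin, so C5=C6 is fixed as Z.
4. 10 ⇐ Ti(OiPr)4-mediated SN2 opening of vinyl epoxy alcohol 9 (penta-2,4-dienal + PrMgBr, then Sharpless kinetic resolution) by acid 5 (methyl (S)-glycidate + allylMgBr, then phosphonoacetylation).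
5. Ring order: eight-membered lactone (metathesis) → ten-membered lactone (ring expansion); the side-chain oxirane is brought in preformed.

Assumption: the stereochemistry is taken exactly as the SMILES is written: ring olefin Z, ring centres 2S,7S,8S,9R, side chain 2E with a (4S,5S)-trans-oxirane.

Lactone numbering used below: C1 = lactone carbonyl, C2 = acyloxy carbon, C5=C6 = ring olefin, C7 and C8 = carbinol carbons, C9 = propyl-bearing carbon.

**Route**

Step 1
Reactants: 1 methyl (2S)-oxirane-2-carboxylate; 2 allylmagnesium bromide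
Product: 4 (2S)-2-hydroxyhex-5-enoic acid, via methyl (2S)-2-hydroxyhex-5-enoate 3 (not isolated)
Conditions: 2 (1.2 equiv, slow addition), CuI (10 mol %), THF, −78 → −40 °C; then LiOH, H2O, 0 °C → rt; then 1 M HCl
Reagents that add atoms: lithium hydroxide, [Li+].[OH-]
Why: Copper-catalysed Grignard opening of the epoxide at the unsubstituted carbon (SN2) followed by saponification in the same flask; the glycidate stereocentre is not touched and becomes C2 (S), and slow addition at −78 °C keeps the allyl reagent off the ester.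

Step 2
Reactants: 4 (2S)-2-hydroxyhex-5-enoic acid
Product: 5 (2S)-2-{[2-(diethoxyphosphoryl)acetyl]oxy}hex-5-enoic acid
Conditions: (EtO)2P(O)CH2COCl (1.3 equiv), CH2Cl2, 0 °C → rt; H2O work-up
Reagents that add atoms: (diethoxyphosphoryl)acetyl chloride, CCOP(=O)(CC(Cl)=O)OCC
Why: Base-free O-acylation of an α-hydroxy acid by an acid chloride (any mixed anhydride is hydrolysed on work-up) installs the Horner–Wadsworth–Emmons handle on O2 without touching C2.

Step 3
Reactants: 6 (2E)-penta-2,4-dienal; 7 propylmagnesium bromide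
Product: 8 racemic (5E)-octa-5,7-dien-4-ol
Conditions: THF, −78 → 0 °C; sat. aq NH4Cl
Reagents that add atoms: none
Why: 1,2-Grignard addition to the dienal gives the racemic dienyl carbinol that carries C6–C12 of the target.

Step 4
Reactants: 8 racemic (5E)-octa-5,7-dien-4-ol
Product: 9 (1R)-1-[(2R,3R)-3-ethenyloxiran-2-yl]butan-1-ol
Conditions: Ti(OiPr)4 (10 mol %), D-(−)-diisopropyl tartrate (15 mol %), t-BuOOH (0.5 equiv), 4 Å MS, CH2Cl2, −20 °C, stopped near 50 % conversion; the unreacted (S)-alcohol is separated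
Reagents that add atoms: tert-butyl hydroperoxide, CC(C)(C)OO
Why: Sharpless kinetic resolution: with D-(−)-tartrate the (R)-alcohol is epoxidised fast at the hydroxyl-directed 5,6-olefin to give the erythro epoxy alcohol, which fixes C9 and C8 (R,R here); the distal vinyl group is not epoxidised.

Step 5
Reactants: 9 (1R)-1-[(2R,3R)-3-ethenyloxiran-2-yl]butan-1-ol; 5 (2S)-2-{[2-(diethoxyphosphoryl)acetyl]oxy}hex-5-enoic acid
Product: 10 (3S,4R,5R)-4,5-dihydroxyoct-1-en-3-yl (2S)-2-{[2-(diethoxyphosphoryl)acetyl]oxy}hex-5-enoate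
Conditions: Ti(OiPr)4 (1.5 equiv), 5 (1.2 equiv), CH2Cl2, 0 °C → rt; 10 % aq tartaric acid
Reagents that add atoms: none
Why: Ti(OiPr)4-mediated regioselective opening of a 2,3-epoxy alcohol by a carboxylic acid (Sharpless C3 opening): the Ti-bound carboxylate attacks the distal, allylic epoxide carbon with inversion, which sets C7 (S) and makes the ester bond without a coupling reagent.

Step 6
Reactants: 10 (3S,4R,5R)-4,5-dihydroxyoct-1-en-3-yl (2S)-2-{[2-(diethoxyphosphoryl)acetyl]oxy}hex-5-enoate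
Product: 11 (3S,6Z,8S)-8-[(1R,2R)-1,2-dihydroxypentyl]-2-oxo-3,4,5,8-tetrahydro-2H-oxocin-3-yl 2-(diethoxyphosphoryl)acetate
Conditions: second-generation Grubbs catalyst RuCl2(=CHPh)(PCy3)(SIMes) (5 mol %), toluene (2 mM), 80 °C
Reagents that add atoms: none
Why: Ring-closing metathesis at high dilution; the eight-membered ring can only contain a cis olefin, so C5=C6 is formed as Z, and the substituents at C2 and C7 help the ester reach the cyclising conformation.

Step 7
Reactants: 11 (3S,6Z,8S)-8-[(1R,2R)-1,2-dihydroxypentyl]-2-oxo-3,4,5,8-tetrahydro-2H-oxocin-3-yl 2-(diethoxyphosphoryl)acetate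
Product: 12 (3S,6Z,8S,9S,10R)-8,9-dihydroxy-2-oxo-10-propyl-3,4,5,8,9,10-hexahydro-2H-oxecin-3-yl 2-(diethoxyphosphoryl)acetate
Conditions: (PhO)2P(O)OH (10 mol %), toluene (5 mM), 40 °C
Reagents that add atoms: none
Why: Proposed new method: an organocatalytic two-atom translactonization ring expansion in which the bifunctional phosphoric acid diester activates the lactone C=O (P–OH) and the C9–OH (P=O), so that O9 adds to C1 through a six-membered transition state to a bridged 2-hydroxy-1,3-dioxane ortho-acid whose collapse with C1–O7 cleavage moves the acyl group from O7 to O9 (directly, or stepwise through the nine-membered O8 ester) and enlarges the ring from eight to ten atoms; no bond at C2, C7, C8, C9 or at the olefin is broken, so all four centres and the Z geometry are carried over, and the equilibrium should be pulled to 12 by loss of the strain and enforced s-cis ester geometry of the eight-membered lactone in favour of a ten-membered ring with a normal ester conformation; the closest known reaction types are the acid-catalysed translactonization ring expansion of ω-hydroxyalkyl lactones by three or four atoms and the diphenyl phosphate-catalysed ring-opening transesterification of lactones by alcohols.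

Step 8
Reactants: 13 (2E)-but-2-en-1-ol
Product: 14 [(2S,3S)-3-methyloxiran-2-yl]methanol
Conditions: Ti(OiPr)4 (5 mol %), L-(+)-diethyl tartrate (6 mol %), t-BuOOH, 4 Å MS, CH2Cl2, −20 °C; non-aqueous work-up
Reagents that add atoms: tert-butyl hydroperoxide, CC(C)(C)OO
Why: Sharpless asymmetric epoxidation; L-(+)-tartrate delivers oxygen to the face of the (E)-allylic alcohol that gives the (2S,3S)-epoxy alcohol, which becomes the (4S,5S)-oxirane of the side chain.

Step 9
Reactants: 14 [(2S,3S)-3-methyloxiran-2-yl]methanol; 12 (3S,6Z,8S,9S,10R)-8,9-dihydroxy-2-oxo-10-propyl-3,4,5,8,9,10-hexahydro-2H-oxecin-3-yl 2-(diethoxyphosphoryl)acetate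
Product: 16 (3S,6Z,8S,9S,10R)-8,9-dihydroxy-2-oxo-10-propyl-3,4,5,8,9,10-hexahydro-2H-oxecin-3-yl (2E)-3-[(2S,3S)-3-methyloxiran-2-yl]prop-2-enoate, via (2R,3S)-3-methyloxirane-2-carbaldehyde 15 (not isolated)
Conditions: (i) 14 (2 equiv), Dess–Martin periodinane, pyridine, CH2Cl2, 0 °C → rt, filter; (ii) filtrate added to 12, LiCl, i-Pr2NEt, MeCN, 0 °C → rt
Reagents that add atoms: none
Why: Dess–Martin oxidation gives the trans-epoxy aldehyde without epimerisation, and the Masamune–Roush Horner–Wadsworth–Emmons olefination (LiCl/amine) is E-selective and mild enough for the free diol, the lactone and the oxirane; no stereocentre is touched.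

**Compound list**

1 | methyl (2S)-oxirane-2-carboxylate | COC(=O)[C@@H]1CO1 | starting material
2 | allylmagnesium bromide | C=CC[Mg]Br | starting material
3 | methyl (2S)-2-hydroxyhex-5-enoate | COC(=O)[C@@H](O)CCC=C | intermediate
4 | (2S)-2-hydroxyhex-5-enoic acid | OC(=O)[C@@H](O)CCC=C | intermediate
5 | (2S)-2-{[2-(diethoxyphosphoryl)acetyl]oxy}hex-5-enoic acid | OC(=O)[C@@H](OC(=O)CP(=O)(OCC)OCC)CCC=C | intermediate
6 | (2E)-penta-2,4-dienal | O=C/C=C/C=C | starting material
7 | propylmagnesium bromide | CCC[Mg]Br | starting material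
8 | racemic (5E)-octa-5,7-dien-4-ol | CCCC(O)/C=C/C=C | intermediate
9 | (1R)-1-[(2R,3R)-3-ethenyloxiran-2-yl]butan-1-ol | C=C[C@H]1O[C@@H]1[C@H](O)CCC | intermediate
10 | (3S,4R,5R)-4,5-dihydroxyoct-1-en-3-yl (2S)-2-{[2-(diethoxyphosphoryl)acetyl]oxy}hex-5-enoate | C=CCC[C@H](OC(=O)CP(=O)(OCC)OCC)C(=O)O[C@@H](C=C)[C@H](O)[C@H](O)CCC | intermediate
11 | (3S,6Z,8S)-8-[(1R,2R)-1,2-dihydroxypentyl]-2-oxo-3,4,5,8-tetrahydro-2H-oxocin-3-yl 2-(diethoxyphosphoryl)acetate | CCC[C@@H](O)[C@@H](O)[C@@H]1/C=C\CC[C@H](OC(=O)CP(=O)(OCC)OCC)C(=O)O1 | intermediate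
12 | (3S,6Z,8S,9S,10R)-8,9-dihydroxy-2-oxo-10-propyl-3,4,5,8,9,10-hexahydro-2H-oxecin-3-yl 2-(diethoxyphosphoryl)acetate | CCC[C@H]1OC(=O)[C@@H](OC(=O)CP(=O)(OCC)OCC)CC/C=C\[C@H](O)[C@@H]1O | intermediate
13 | (2E)-but-2-en-1-ol | C/C=C/CO | starting material
14 | [(2S,3S)-3-methyloxiran-2-yl]methanol | C[C@@H]1O[C@H]1CO | intermediate
15 | (2R,3S)-3-methyloxirane-2-carbaldehyde | C[C@@H]1O[C@H]1C=O | intermediate
16 | (3S,6Z,8S,9S,10R)-8,9-dihydroxy-2-oxo-10-propyl-3,4,5,8,9,10-hexahydro-2H-oxecin-3-yl (2E)-3-[(2S,3S)-3-methyloxiran-2-yl]prop-2-enoate | CCC[C@H]1OC(=O)[C@@H](OC(=O)/C=C/[C@@H]2O[C@H]2C)CC/C=C\[C@H](O)[C@@H]1O | target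

**Step count and risks**

Total steps: 9. Longest linear sequence: 6 steps (1 → 2 → 5 → 6 → 7 → 9, or 3 → 4 → 5 → 6 → 7 → 9).

The three steps most likely to fail are step 7, step 6 and step 5.

Step 7 (the proposed ring expansion). The risk is that the equilibrium between the eight-, nine- and ten-membered lactones does not lie far enough on the side of 12, or that the catalyst is too slow. The fallback uses only known chemistry; it sets out from acid 5 and comes back to the route at 12.
- (E)-Hex-2-enal and vinylmagnesium bromide give racemic (4E)-octa-1,4-dien-3-ol F1.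
- Sharpless kinetic resolution with L-(+)-diisopropyl tartrate gives (1S)-1-[(2S,3S)-3-propyloxiran-2-yl]prop-2-en-1-ol F2.
- Ti(OiPr)4-mediated opening by acid 5 at the propyl-bearing epoxide carbon (inversion) gives the C9 ester (3S,4S,5R)-3,4-dihydroxyoct-1-en-5-yl (2S)-2-{[2-(diethoxyphosphoryl)acetyl]oxy}hex-5-enoate F3.
- 2,2-Dimethoxypropane/PPTS gives the acetonide (1R)-1-[(4R,5S)-5-ethenyl-2,2-dimethyl-1,3-dioxolan-4-yl]butyl (2S)-2-{[2-(diethoxyphosphoryl)acetyl]oxy}hex-5-enoate F4.
- Ring-closing metathesis with the second-generation Grubbs catalyst RuCl2(=CHPh)(PCy3)(SIMes) in hot toluene, run to equilibrium, gives the (Z)-configured 8,9-O-isopropylidene acetal of 12 (oxecin numbering) F5; Z is the thermodynamic olefin isomer of such acetonide-bridged ten-membered lactones.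
- Aqueous acid (1 M HCl, THF) removes the acetonide and gives 12.

Step 6 (metathesis to an eight-membered lactone). The risk is oligomerisation or no ring closure, because the ester prefers an extended conformation and the free diol can bind ruthenium. The fallback sets out from 10 and comes back at 11.
- The 8,9-diol is tied up with 2,2-dimethoxypropane/PPTS as (1S)-1-[(4R,5R)-2,2-dimethyl-5-propyl-1,3-dioxolan-4-yl]prop-2-en-1-yl (2S)-2-{[2-(diethoxyphosphoryl)acetyl]oxy}hex-5-enoate F6. This removes the chelating hydroxyls and places a compact ring next to the carbinol.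
- Ring-closing metathesis under the same conditions gives (3S,6Z,8S)-8-[(4R,5R)-2,2-dimethyl-5-propyl-1,3-dioxolan-4-yl]-2-oxo-3,4,5,8-tetrahydro-2H-oxocin-3-yl 2-(diethoxyphosphoryl)acetate F7.
- 80 % aqueous acetic acid at room temperature frees the diol and returns 11.

Step 5 (Ti-mediated opening of a vinyl epoxide by a functionalised acid). The risks are SN2′ attack, acyl migration to O8, and isopropoxide exchange on the activated ester. The fallback separates the stereo-defining opening from the fragment coupling; it sets out from 9 and comes back at 10.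
- Ti(OiPr)4 and benzoic acid (the standard nucleophile for this opening) give (3S,4R,5R)-4,5-dihydroxyoct-1-en-3-yl benzoate F8.
- Et3SiOTf/2,6-lutidine gives (3S,4S,5R)-4,5-bis[(triethylsilyl)oxy]oct-1-en-3-yl benzoate F9.
- i-Bu2AlH at −78 °C removes the benzoate to give (3S,4S,5R)-4,5-bis[(triethylsilyl)oxy]oct-1-en-3-ol F10.
- Carbodiimide esterification with acid 5 (EDC·HCl, DMAP) gives (3S,4S,5R)-4,5-bis[(triethylsilyl)oxy]oct-1-en-3-yl (2S)-2-{[2-(diethoxyphosphoryl)acetyl]oxy}hex-5-enoate F11.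
- HF·pyridine in THF at 0 °C removes both silyl groups and gives 10.

Further compounds
F1 | step 7 | racemic (4E)-octa-1,4-dien-3-ol | C=CC(O)/C=C/CCC
F2 | step 7 | (1S)-1-[(2S,3S)-3-propyloxiran-2-yl]prop-2-en-1-ol | C=C[C@H](O)[C@@H]1O[C@H]1CCC
F3 | step 7 | (3S,4S,5R)-3,4-dihydroxyoct-1-en-5-yl (2S)-2-{[2-(diethoxyphosphoryl)acetyl]oxy}hex-5-enoate | C=CCC[C@H](OC(=O)CP(=O)(OCC)OCC)C(=O)O[C@H](CCC)[C@@H](O)[C@@H](O)C=C
F4 | step 7 | (1R)-1-[(4R,5S)-5-ethenyl-2,2-dimethyl-1,3-dioxolan-4-yl]butyl (2S)-2-{[2-(diethoxyphosphoryl)acetyl]oxy}hex-5-enoate | C=CCC[C@H](OC(=O)CP(=O)(OCC)OCC)C(=O)O[C@H](CCC)[C@H]1OC(C)(C)O[C@H]1C=C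
F5 | step 7 | (Z)-8,9-O-isopropylidene acetal of 12 | CCC[C@H]1OC(=O)[C@@H](OC(=O)CP(=O)(OCC)OCC)CC/C=C\[C@@H]2OC(C)(C)O[C@H]12
F6 | step 6 | (1S)-1-[(4R,5R)-2,2-dimethyl-5-propyl-1,3-dioxolan-4-yl]prop-2-en-1-yl (2S)-2-{[2-(diethoxyphosphoryl)acetyl]oxy}hex-5-enoate | C=CCC[C@H](OC(=O)CP(=O)(OCC)OCC)C(=O)O[C@@H](C=C)[C@@H]1OC(C)(C)O[C@@H]1CCC
F7 | step 6 | (3S,6Z,8S)-8-[(4R,5R)-2,2-dimethyl-5-propyl-1,3-dioxolan-4-yl]-2-oxo-3,4,5,8-tetrahydro-2H-oxocin-3-yl 2-(diethoxyphosphoryl)acetate | CCC[C@H]1OC(C)(C)O[C@H]1[C@@H]2/C=C\CC[C@H](OC(=O)CP(=O)(OCC)OCC)C(=O)O2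
F8 | step 5 | (3S,4R,5R)-4,5-dihydroxyoct-1-en-3-yl benzoate | C=C[C@H](OC(=O)c1ccccc1)[C@H](O)[C@H](O)CCC
F9 | step 5 | (3S,4S,5R)-4,5-bis[(triethylsilyl)oxy]oct-1-en-3-yl benzoate | C=C[C@H](OC(=O)c1ccccc1)[C@H](O[Si](CC)(CC)CC)[C@H](O[Si](CC)(CC)CC)CCC
F10 | step 5 | (3S,4S,5R)-4,5-bis[(triethylsilyl)oxy]oct-1-en-3-ol | C=C[C@H](O)[C@H](O[Si](CC)(CC)CC)[C@H](O[Si](CC)(CC)CC)CCC
F11 | step 5 | (3S,4S,5R)-4,5-bis[(triethylsilyl)oxy]oct-1-en-3-yl (2S)-2-{[2-(diethoxyphosphoryl)acetyl]oxy}hex-5-enoate | C=CCC[C@H](OC(=O)CP(=O)(OCC)OCC)C(=O)O[C@@H](C=C)[C@H](O[Si](CC)(CC)CC)[C@H](O[Si](CC)(CC)CC)CCC
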